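**Plan**

- Retrosynthesis: the C6–Br bond is traded for C6–Si with the opposite alkene geometry. The butenolide is then cut at O1–C5 and C4–C5 into trimethylsilylacetylene and a 3,3-dibromoacrylic acid. Its CBr2 carbon is removed by a retro-Ramirez olefination to an α-keto ester, which is the ozonolysis product of an acetylated Morita–Baylis–Hillman adduct of butanal and tert-butyl acrylate.
- Enabling feature (ring numbered O1, C2 carbonyl, C3, C4, C5, exocyclic C6): C4 holds a bromine and the bond to C5, and C3 holds the C2 carboxyl carbon. C3=C4 is therefore a geminal dibromoalkene in which the bromine cis to the C2 carboxyl has been replaced by the alkyne carbon C5, to which O1 has added.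
- Forward order: the open chain C1'–C3(–C2)=C4Br2 is built in steps 1–5. The only ring closes in step 6, where C4–C5 and O1–C5 form in one flask. The C6 bromine is set in step 7.
- Stereochemistry: C1' (R) is selected by lipase-catalysed kinetic resolution of the racemic adduct and carried through untouched. The E geometry at C5=C6 comes from anti addition of O1 and H to the alkyne (Z silane), followed by anti bromination and anti bromide–silyl elimination, which inverts it.

Key step: step 6

Assumption: the lipase is taken to acylate the (R)-alcohol of 3 faster, as the empirical size rule for secondary alcohols predicts with the acrylate arm as the larger substituent; if the sense were opposite, the unreacted alcohol would be acetylated with Ac2O and enter the route as the same compound 4.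

**Route**

Step 1
Reactants: 1 butanal; 2 tert-butyl acrylate
Product: 3 tert-butyl 3-hydroxy-2-methylidenehexanoate (racemic)
Conditions: quinuclidine (25 mol %), MeOH (0.75 equiv), no further solvent, rt
Reagents that add atoms: none
Why: Morita–Baylis–Hillman reaction: quinuclidine adds to the acrylate, the ammonium enolate adds to butanal, and proton transfer (eased by methanol) with loss of the amine should give the allylic alcohol, its stereocentre forming without control as the racemate.

Step 2
Reactants: 3 tert-butyl 3-hydroxy-2-methylidenehexanoate (racemic)
Product: 4 tert-butyl (3R)-3-(acetyloxy)-2-methylidenehexanoate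
Conditions: Burkholderia cepacia lipase (immobilised), vinyl acetate (3 equiv), tert-butyl methyl ether, 30 °C, stopped near 40 % conversion; chromatographic removal of unreacted (S)-3
Reagents that add atoms: vinyl acetate, CC(=O)OC=C
Why: Enzymatic kinetic resolution by irreversible transesterification: the lipase should acylate the enantiomer whose larger acrylate arm and smaller propyl arm fit its pockets, here the (R)-alcohol, with vinyl acetate making the transfer irreversible as acetaldehyde leaves and the early stop keeping the acetate fraction enantiomerically enriched, so the only stereocentre of the target is fixed here by selection while (S)-3 is left behind.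

Step 3
Reactants: 4 tert-butyl (3R)-3-(acetyloxy)-2-methylidenehexanoate
Product: 5 tert-butyl (3R)-3-(acetyloxy)-2-oxohexanoate
Conditions: O3, CH2Cl2, −78 °C; then Me2S, −78 °C to rt; crude product dried azeotropically (toluene) and used at once
Reagents that add atoms: ozone, [O-][O+]=O
Why: Ozonolysis with reductive work-up: 1,3-dipolar cycloaddition of ozone to the 1,1-disubstituted alkene, cycloreversion and reduction of the ozonide by dimethyl sulfide should leave the α-keto ester under neutral conditions that neither cleave the acetate or the tert-butyl ester nor enolise the C3–H next to the new ketone.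

Step 4
Reactants: 5 tert-butyl (3R)-3-(acetyloxy)-2-oxohexanoate; 6 carbon tetrabromide
Product: 7 tert-butyl 2-[(1R)-1-(acetyloxy)butyl]-3,3-dibromoprop-2-enoate
Conditions: 6 (2 equiv), PPh3 (4 equiv), CH2Cl2, 0 °C, ylide preformed, then 5 added
Reagents that add atoms: none
Why: Ramirez dibromo-olefination (first stage of the Corey–Fuchs sequence): the ylide Ph3P=CBr2 formed from CBr4 and PPh3 should undergo a Wittig reaction at the ketone carbonyl, which the neighbouring ester activates, under non-basic conditions at 0 °C that leave the acetoxy-bearing stereocentre untouched.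

Step 5
Reactants: 7 tert-butyl 2-[(1R)-1-(acetyloxy)butyl]-3,3-dibromoprop-2-enoate
Product: 8 2-[(1R)-1-(acetyloxy)butyl]-3,3-dibromoprop-2-enoic acid
Conditions: CF3CO2H/CH2Cl2 1:4, 0 °C to rt
Reagents that add atoms: none
Why: Acidolysis of a tert-butyl ester: protonation and loss of the tert-butyl cation as 2-methylpropene should free the carboxylic acid, while the acetate, the vinylic bromides and the allylic C–O bond on an electron-poor tetrasubstituted alkene are stable to CF3CO2H.

Step 6
Reactants: 8 2-[(1R)-1-(acetyloxy)butyl]-3,3-dibromoprop-2-enoic acid; 9 ethynyl(trimethyl)silane (trimethylsilylacetylene)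
Product: 11 (1R)-1-{(5Z)-4-bromo-2-oxo-5-[(trimethylsilyl)methylidene]-2,5-dihydrofuran-3-yl}butyl acetate, via bromoenynoic acid 10 (not isolated)
Conditions: 9 (1.1 equiv), PdCl2(PPh3)2 (5 mol %), CuI (10 mol %), Et3N (3 equiv), degassed MeCN, rt
Reagents that add atoms: none
Why: Zerovalent palladium generated from PdCl2(PPh3)2 should insert into the C–Br bond cis to the carboxylate, the copper acetylide of 9 transmetalates, and reductive elimination forms C4–C5 to give the enynoate 10, whose carboxylate then adds to the metal-coordinated alkyne and is released by protonolysis. The closest known reaction type is the tandem Sonogashira coupling–lactonisation of (Z)-3-halopropenoic acids with terminal alkynes to (Z)-5-ylidenebutenolides; the second geminal bromine, which stays on C4, is the only new element. The ring closes 5-exo-dig through O1–C5, because attack at C5 places the developing positive charge beta to silicon and avoids the hindered silyl-bearing C6 that a 6-endo closure would require. No stereocentre is formed; the exocyclic geometry follows from anti oxymetalation and protonolysis with retention, which leave silicon cis to O1 (Z). The step needs site selectivity between the two geminal bromides, expected from carboxylate coordination to palladium and from the bromide next to the branched C1' arm being the more shielded one. It also needs a stop after one coupling, which the limited amount of 9 and the hindered position of the remaining C4–Br should secure, and oxidative addition at C–Br at room temperature should outrun ionisation of the allylic acetate on its tetrasubstituted, electron-poor alkene.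

Step 7
Reactants: 11 (1R)-1-{(5Z)-4-bromo-2-oxo-5-[(trimethylsilyl)methylidene]-2,5-dihydrofuran-3-yl}butyl acetate
Product: 14 (1R)-1-[(5E)-4-bromo-5-(bromomethylidene)-2-oxo-2,5-dihydrofuran-3-yl]butyl acetate (acetoxyfimbrolide), via (5R)-tribromide 12 (not isolated), via (5S)-tribromide 13 (not isolated)
Conditions: Br2 (1.05 equiv), CH2Cl2, −78 °C, dark; then CsF (2 equiv), 18-crown-6 (cat.), MeCN, −20 to 0 °C
Reagents that add atoms: bromine, BrBr
Why: Bromodesilylation of an alkenylsilane with inversion: bromine should add anti across the electron-rich C5=C6 enol-ester bond through a bromonium ion (an open C5 cation being disfavoured by the acylated oxygen and the bromo-enoate, and the tetrasubstituted electron-poor C3=C4 bond not reacting), and fluoride attack on silicon then expels the C5 bromide from the antiperiplanar conformer, so that the Z silane is converted into the E bromide with bromine cis to C4.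

**Compound list**

1 | butanal | CCCC=O | starting material
2 | tert-butyl acrylate | C=CC(=O)OC(C)(C)C | starting material
3 | tert-butyl 3-hydroxy-2-methylidenehexanoate (racemic) | CCCC(O)C(=C)C(=O)OC(C)(C)C | intermediate
4 | tert-butyl (3R)-3-(acetyloxy)-2-methylidenehexanoate | CCC[C@@H](OC(C)=O)C(=C)C(=O)OC(C)(C)C | intermediate
5 | tert-butyl (3R)-3-(acetyloxy)-2-oxohexanoate | CCC[C@@H](OC(C)=O)C(=O)C(=O)OC(C)(C)C | intermediate
6 | carbon tetrabromide | BrC(Br)(Br)Br | starting material
7 | tert-butyl 2-[(1R)-1-(acetyloxy)butyl]-3,3-dibromoprop-2-enoate | CCC[C@@H](OC(C)=O)C(C(=O)OC(C)(C)C)=C(Br)Br | intermediate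
8 | 2-[(1R)-1-(acetyloxy)butyl]-3,3-dibromoprop-2-enoic acid | CCC[C@@H](OC(C)=O)C(C(=O)O)=C(Br)Br | intermediate
9 | ethynyl(trimethyl)silane (trimethylsilylacetylene) | C#C[Si](C)(C)C | starting material
10 | (2E)-2-[(1R)-1-(acetyloxy)butyl]-3-bromo-5-(trimethylsilyl)pent-2-en-4-ynoic acid (present as its triethylammonium salt) | CCC[C@@H](OC(C)=O)/C(C(=O)O)=C(\Br)C#C[Si](C)(C)C | intermediate (not isolated)
11 | (1R)-1-{(5Z)-4-bromo-2-oxo-5-[(trimethylsilyl)methylidene]-2,5-dihydrofuran-3-yl}butyl acetate | CCC[C@@H](OC(C)=O)C1=C(Br)/C(=C/[Si](C)(C)C)OC1=O | intermediate
12 | (1R)-1-{(5R)-4,5-dibromo-5-[(R)-bromo(trimethylsilyl)methyl]-2-oxo-2,5-dihydrofuran-3-yl}butyl acetate (anti adduct) | CCC[C@@H](OC(C)=O)C1=C(Br)[C@@](Br)([C@@H](Br)[Si](C)(C)C)OC1=O | intermediate (not isolated)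
13 | (1R)-1-{(5S)-4,5-dibromo-5-[(S)-bromo(trimethylsilyl)methyl]-2-oxo-2,5-dihydrofuran-3-yl}butyl acetate (anti adduct from the other face) | CCC[C@@H](OC(C)=O)C1=C(Br)[C@](Br)([C@H](Br)[Si](C)(C)C)OC1=O | intermediate (not isolated)
14 | (1R)-1-[(5E)-4-bromo-5-(bromomethylidene)-2-oxo-2,5-dihydrofuran-3-yl]butyl acetate (acetoxyfimbrolide) | CCC[C@@H](OC(C)=O)C1=C(Br)/C(=C\Br)OC1=O | target

**Step count**

Total steps: 7. Longest linear sequence: 7 steps (1 to 14).

**Steps most likely to fail**

1. Step 6. Oxidative addition may occur at the bromide next to the C1' arm, a second coupling may follow at C4, zerovalent palladium may ionise the allylic acetate, or the carboxylate may close 6-endo or the alkyne may lose silicon. The fallback separates carbon–carbon bond formation from ring closure. It sets out from ester 7. A Negishi coupling with (trimethylsilylethynyl)zinc chloride (Me3SiC≡CZnCl, from 9, n-BuLi and ZnCl2) under PdCl2(DPEphos) in THF at 0 °C is a system with a good record for mono-alkynylation of 1,1-dibromoalkenes at the less hindered bromide, and here no carboxylate effect is involved. It should give tert-butyl (2E)-2-[(1R)-1-(acetyloxy)butyl]-3-bromo-5-(trimethylsilyl)pent-2-en-4-ynoate F1. CF3CO2H in CH2Cl2 then frees acid 10, now isolated. PdCl2(MeCN)2 (5 mol %) with Et3N in MeCN should close it 5-exo-dig by anti oxypalladation with divalent palladium only, so the allylic acetate meets no zerovalent palladium. The fallback returns to the route at 11.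

2. Step 7. Stereospecificity may be lost through bond rotation in an open C5 cation before bromide capture, or through addition–elimination of bromide or fluoride at C6 that turns the E bromide into the more stable Z isomer; fluoride may also attack the acetate or the enol lactone. The fallback installs the C6 bromine by anti bromolactonisation instead of bromodesilylation. It sets out from ester 7. Negishi coupling with ethynylzinc bromide (HC≡CZnBr; PdCl2(DPEphos), THF, 0 °C) should give tert-butyl (2E)-2-[(1R)-1-(acetyloxy)butyl]-3-bromopent-2-en-4-ynoate F2. CF3CO2H in CH2Cl2 should give (2E)-2-[(1R)-1-(acetyloxy)butyl]-3-bromopent-2-en-4-ynoic acid F3. N-Bromosuccinimide with KHCO3 in CH2Cl2/H2O should then add the carboxylate oxygen and bromine anti across the terminal alkyne (5-exo-dig, Markovnikov), which places bromine trans to O1 and gives 14 directly.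

3. Step 2. The lipase may discriminate poorly between the propyl and acrylate arms or acylate the hindered alcohol too slowly, and the enantiomeric purity of every later compound rests on this step. The fallback replaces resolution by asymmetric catalysis. It sets out from butanal 1, which is combined with 1,1,1,3,3,3-hexafluoropropan-2-yl acrylate under β-isocupreidine catalysis (10 mol %, DMF, −55 °C). This enantioselective Morita–Baylis–Hillman reaction should give 1,1,1,3,3,3-hexafluoropropan-2-yl (3R)-3-hydroxy-2-methylidenehexanoate F4. The activated ester is hydrolysed (LiOH, THF/H2O, 0 °C) to (3R)-3-hydroxy-2-methylidenehexanoic acid F5. The acid is esterified with N,N-dimethylformamide di-tert-butyl acetal (toluene, 80 °C) to tert-butyl (3R)-3-hydroxy-2-methylidenehexanoate F6. Acetylation (Ac2O, pyridine, DMAP cat., CH2Cl2, 0 °C) rejoins the route at 4.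

**Further compounds**

F1 | step 6 | tert-butyl (2E)-2-[(1R)-1-(acetyloxy)butyl]-3-bromo-5-(trimethylsilyl)pent-2-en-4-ynoate | CCC[C@@H](OC(C)=O)/C(C(=O)OC(C)(C)C)=C(\Br)C#C[Si](C)(C)C
F2 | step 7 | tert-butyl (2E)-2-[(1R)-1-(acetyloxy)butyl]-3-bromopent-2-en-4-ynoate | CCC[C@@H](OC(C)=O)/C(C(=O)OC(C)(C)C)=C(\Br)C#C
F3 | step 7 | (2E)-2-[(1R)-1-(acetyloxy)butyl]-3-bromopent-2-en-4-ynoic acid | CCC[C@@H](OC(C)=O)/C(C(=O)O)=C(\Br)C#C
F4 | step 2 | 1,1,1,3,3,3-hexafluoropropan-2-yl (3R)-3-hydroxy-2-methylidenehexanoate | CCC[C@@H](O)C(=C)C(=O)OC(C(F)(F)F)C(F)(F)F
F5 | step 2 | (3R)-3-hydroxy-2-methylidenehexanoic acid | CCC[C@@H](O)C(=C)C(=O)O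
F6 | step 2 | tert-butyl (3R)-3-hydroxy-2-methylidenehexanoate | CCC[C@@H](O)C(=C)C(=O)OC(C)(C)C
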